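The data are simulated for substances that don't exist; noise was put on by code.

At early times the delta and theta runs stand close, 1.9 % against 2.0 % of the free monomer in chains at 0.250 d. Then both speed up, so I read the chains as being begun during the run and not at once.

| flask | free monomer | initiator | remark | time |
|---|---|---|---|---|
| delta | 0.80 M | 2 mM | run made earlier |  |
| theta | 0.80 M | 3 mM | run made earlier |  |
| Thursday's | 0.80 M | 4.0 mM |  | 4.0 d |
| Monday's | 0.80 M | 4.0 mM |  | 1.2 d |

| run | time / d | monomer in chains / % |
|---|---|---|
| delta | 0.250 | 1.9 |
| delta | 0.833 | 7.7 |
| delta | 1.67 | 22.4 |
| delta | 2.50 | 37.5 |
| delta | 3.00 | 46.3 |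
| theta | 0.250 | 2.0 |
| theta | 0.833 | 9.6 |
| theta | 1.67 | 32.0 |
| theta | 2.50 | 51.7 |
| theta | 3.00 | 60.7 |

(readings scatter by 1 percentage point)

- which of the two ends with the longer chains by the average number of monomer units in a chain (chains begun, living or dead) ("neither" if they lie within 10 %) (Thursday's / Monday's / neither)
- average number of monomer units in a chain (chains begun, living or dead) at the end, Thursday's
- average number of monomer units in a chain (chains begun, living or dead) at the end, Monday's

- the average divides the monomer in chains by the number of chains begun, living and dead together
- the earlier runs do not show the number of chains; that part of a forecast is a guess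

I write x for the fraction of the free monomer in chains and work with the logarithm ln(charge/left). At 3.00 d the readings give 0.622 for delta and 0.934 for theta, a ratio of 1.50 against 1.50 in initiator, so at a given time and with this charge of free monomer I let the logarithm follow the initiator charge.

Thursday's and Monday's hold twice delta's initiator. Doubling delta's logarithm gives x = 0.712 at 3.00 d, and Thursday's runs on past that time. It gives x = 0.398 at 1.67 d, and Monday's stops short of that time.

Free monomer charged over initiator charged is 200; I call this the charge ratio. The average length is then charge ratio × x / f, where f is the fraction of the initiator that has begun a chain, the initiator efficiency. The readings do not show f. With f guessed at one in both flasks, my estimate is above 142 for Thursday's and below 79.6 for Monday's, so I expect Thursday's to end with the longer chains.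

The forecast says Thursday's, with 170 for Thursday's and 74 for Monday's, its chain count being “a guess, assuming one chain per initiator”.

The flask gives 308 for Thursday's and 122 for Monday's, so Thursday's ends with the longer chains.

    free monomer + initiator → living end + monomer in chains (k = 7.20 × 10⁻⁶ M⁻¹ s⁻¹)
    free monomer + living end → monomer in chains + living end, rate k2*[living end]*[free monomer] (k = 0.00290 M⁻¹ s⁻¹)
    initiator + monomer in chains → spent initiator (k = 2.40 × 10⁻⁵ M⁻¹ s⁻¹)

Turned round, the rule gives f from the length: Thursday's, with 81.3 % in chains at the end, has f = 0.527, about half of its initiator, while spent initiator holds 0.455 of that charge. The neighbour of Thursday's charged with 0.010 M of initiator has a charge ratio of 80.0, 96.0 % in chains and a length of 191, so its f is 0.402.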